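**Retrosynthetic overview**

1. Locants: lactone O1, C2(=O), C3=C4, C5, C6; chain C1'=C2', C3', C4'(OH), C5', C6'(OH), C7', C8'(OH), C9'=C10'–Ph. Target 21 comes from acetal 20, which comes from cross-metathesis at C1'=C2' of homoallylic alcohol 14 with vinyl lactone 19.
2. 14 comes from aldehyde 12 (C4') by reagent-controlled 1,3-anti allylation; 12 comes from dioxane 10 by desilylation and oxidation.
3. Feature the plan rests on: C8' is a carbinol allylic to the styrene unit C9'=C10'–Ph and 1,3-syn to the C6' oxygen. Its isomer with the hydroxyl on benzylic C10' and the alkene at C8'=C9' is less stable, so the C8'–O bond can be made reversibly and locked in the chair dioxane O–C6'–C7'–C8'–O–CHPh (7 + 8 to 10, Re2O7).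
4. 7 comes from cross-metathesis of (S)-homoallylic alcohol 5 (from propane-1,3-diol 1) with racemic 6; 19 comes from acrolein 15 by allylation, acryloylation and ring-closing metathesis.
5. Ring order: 1,3-dioxane (step 5), then the dihydropyranone on the separate fragment (step 11); the dioxane is opened last (step 13).

Key step: step 5

Remark on the chemistry: (−)-Ipc2B(allyl), the allylborane derived from (+)-α-pinene, is taken to add to the Si face of aldehydes and (+)-Ipc2B(allyl) to the Re face; both are used as purchased pentane solutions.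

Step 1
Reactants: 1 propane-1,3-diol
Product: 2 3-[(tert-butyldiphenylsilyl)oxy]propan-1-ol
Conditions: TBDPSCl (1 equiv), imidazole, 1 (3 equiv), THF, 0 °C to rt
Reagents that add atoms: tert-butyl(chloro)diphenylsilane, CC(C)(C)[Si](Cl)(c1ccccc1)c1ccccc1
Why: Silylation of a primary alcohol with a bulky chlorosilane, in which the excess of diol should make the monoether the main product on statistical grounds; no stereocentre is formed.

Step 2
Reactants: 2 3-[(tert-butyldiphenylsilyl)oxy]propan-1-ol
Product: 3 3-[(tert-butyldiphenylsilyl)oxy]propanal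
Conditions: Dess–Martin periodinane, CH2Cl2, 0 °C to rt
Reagents that add atoms: none
Why: Dess–Martin oxidation should stop at the aldehyde under near-neutral conditions that leave the silyl ether untouched.

Step 3
Reactants: 3 3-[(tert-butyldiphenylsilyl)oxy]propanal
Product: 5 (3S)-1-[(tert-butyldiphenylsilyl)oxy]hex-5-en-3-ol, via diisopinocampheylborinate ester 4 (not isolated)
Conditions: (−)-Ipc2B(allyl), Et2O, −78 °C; then NaOH, H2O2, 0 °C to rt
Reagents that add atoms: (−)-B-allyldiisopinocampheylborane, C=CCB([C@@H]1C[C@@H]2C[C@H]([C@H]1C)C2(C)C)[C@@H]1C[C@@H]2C[C@H]([C@H]1C)C2(C)C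
Why: Brown allylation, in which allyl is transferred through a closed chair six-membered transition state and the isopinocampheyl groups expose the Si face of the aldehyde, so C6' should be set as S under reagent control before alkaline peroxide cleaves borinate 4.

Step 4
Reactants: 5 (3S)-1-[(tert-butyldiphenylsilyl)oxy]hex-5-en-3-ol; 6 1-phenylprop-2-en-1-ol (racemic)
Product: 7 (2E,5S)-7-[(tert-butyldiphenylsilyl)oxy]-1-phenylhept-2-ene-1,5-diol (both C1 epimers)
Conditions: second-generation Hoveyda–Grubbs catalyst RuCl2(SIMes)(=CH-C6H4-2-OiPr) (5 mol%), 6 (3 equiv), 1,4-benzoquinone (10 mol%), CH2Cl2, 40 °C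
Reagents that add atoms: none
Why: Olefin cross-metathesis between the terminal homoallylic alkene and an excess of the slowly homodimerising secondary allylic alcohol should give mainly the E alkene, with C6' untouched and C10' deliberately left as both epimers; benzoquinone suppresses ruthenium hydride isomerisation of 6.

Step 5
Reactants: 7 (2E,5S)-7-[(tert-butyldiphenylsilyl)oxy]-1-phenylhept-2-ene-1,5-diol (both C1 epimers); 8 benzaldehyde dimethyl acetal
Product: 10 tert-butyl{2-[(2R,4R,6R)-2-phenyl-6-[(E)-2-phenylethenyl]-1,3-dioxan-4-yl]ethoxy}diphenylsilane (all-cis), via transposed cinnamyl 1,3-diol 9 (not isolated)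
Conditions: Re2O7 (5 mol%), 8 (3 equiv), CH2Cl2, 0 °C to rt; Et3N quench
Reagents that add atoms: none
Why: Re2O7 turns the C10' benzylic allylic alcohol into its perrhenate ester, which delivers oxygen to C8' by a [3,3] shift (or through a tight 1-phenylallyl ion pair) and moves the alkene to C9'=C10' into conjugation with phenyl, while the HReO4 formed in situ catalyses acetal exchange of the C6' and C8' hydroxyls with 8. The closest known reaction type is the Re2O7-catalysed 1,3-transposition of δ-hydroxy allylic alcohols with in situ benzylidene acetal capture to give syn-1,3-diol acetals, of which the secondary aryl carbinol used here is a substrate variation. The 1,3-dioxane closes by 6-endo attack of the C8' oxygen on the benzylidene oxocarbenium ion carried by the C6' oxygen (equivalently, 6-exo capture of the allyl cation at C8' by the hemiacetal oxygen), and this closure is reversible. C8' and the acetal carbon are both set under thermodynamic control by C6' through the chair dioxane, in which the silyloxyethyl, styryl and phenyl groups are all equatorial. Because the transposition and ionisation of the cinnamyl C8'–O bond stay reversible, both C10' epimers of 7, any Z alkene and any anti acetal formed kinetically should drain into the one all-cis product, so racemic 6 suffices. The step needs oxygen at C8' and not C10', and syn and not anti, which styrene conjugation and the all-equatorial chair secure; the competing 3,6-dihydro-2H-pyran (C6' hydroxyl attacking C10') requires a Z allyl cation and is held back by the E alkene and by excess 8 masking the C6' hydroxyl.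

Step 6
Reactants: 10 tert-butyl{2-[(2R,4R,6R)-2-phenyl-6-[(E)-2-phenylethenyl]-1,3-dioxan-4-yl]ethoxy}diphenylsilane
Product: 11 2-[(2R,4R,6R)-2-phenyl-6-[(E)-2-phenylethenyl]-1,3-dioxan-4-yl]ethan-1-ol
Conditions: Bu4NF, THF, 0 °C to rt
Reagents that add atoms: none
Why: Fluoride-mediated desilylation cleaves only the Si–O bond, while the base-stable benzylidene acetal and its three stereocentres should remain intact.

Step 7
Reactants: 11 2-[(2R,4R,6R)-2-phenyl-6-[(E)-2-phenylethenyl]-1,3-dioxan-4-yl]ethan-1-ol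
Product: 12 2-[(2R,4S,6R)-2-phenyl-6-[(E)-2-phenylethenyl]-1,3-dioxan-4-yl]acetaldehyde
Conditions: TEMPO (10 mol%), PhI(OAc)2, CH2Cl2, rt; used at once
Reagents that add atoms: none
Why: Oxoammonium (TEMPO) oxidation with PhI(OAc)2 as terminal oxidant should convert the primary alcohol into the aldehyde without over-oxidation or attack on the styryl alkene or the acetal, and immediate use avoids β-elimination of the acetal oxygen.

Step 8
Reactants: 12 2-[(2R,4S,6R)-2-phenyl-6-[(E)-2-phenylethenyl]-1,3-dioxan-4-yl]acetaldehyde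
Product: 14 (2S)-1-[(2R,4R,6R)-2-phenyl-6-[(E)-2-phenylethenyl]-1,3-dioxan-4-yl]pent-4-en-2-ol, via diisopinocampheylborinate ester 13 (not isolated)
Conditions: (−)-Ipc2B(allyl), Et2O, −78 °C; then NaOH, H2O2, 0 °C
Reagents that add atoms: (−)-B-allyldiisopinocampheylborane, C=CCB([C@@H]1C[C@@H]2C[C@H]([C@H]1C)C2(C)C)[C@@H]1C[C@@H]2C[C@H]([C@H]1C)C2(C)C
Why: Brown allylation under reagent control, in which Si-face delivery should set C4' as S (1,3-anti to the C6' oxygen) because the non-chelating closed transition state makes the weak bias of the β-acetal oxygen subordinate to the reagent.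

Step 9
Reactants: 15 acrolein
Product: 17 (3R)-hexa-1,5-dien-3-ol, via diisopinocampheylborinate ester 16 (not isolated)
Conditions: (+)-Ipc2B(allyl), Et2O/pentane, −78 °C; then NaOH, H2O2; product handled as a concentrated solution (volatile)
Reagents that add atoms: (+)-B-allyldiisopinocampheylborane, C=CCB([C@H]1C[C@H]2C[C@@H]([C@@H]1C)C2(C)C)[C@H]1C[C@H]2C[C@@H]([C@@H]1C)C2(C)C
Why: Brown allylation with the enantiomeric borane, in which 1,2-addition to the enal on the Re face through the closed transition state should set the carbinol carbon (the future C6) as R.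

Step 10
Reactants: 17 (3R)-hexa-1,5-dien-3-ol
Product: 18 (3R)-hexa-1,5-dien-3-yl prop-2-enoate
Conditions: acryloyl chloride, Et3N, DMAP (cat.), CH2Cl2, 0 °C
Reagents that add atoms: acryloyl chloride, C=CC(=O)Cl
Why: O-acylation of the secondary alcohol with an acid chloride under amine base and DMAP catalysis does not break the C–O bond, so the R configuration is retained.

Step 11
Reactants: 18 (3R)-hexa-1,5-dien-3-yl prop-2-enoate
Product: 19 (6R)-6-ethenyl-5,6-dihydro-2H-pyran-2-one
Conditions: first-generation Grubbs catalyst RuCl2(PCy3)2(=CHPh) (5 mol%), Ti(OiPr)4 (0.3 equiv), CH2Cl2 (0.01 M), reflux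
Reagents that add atoms: none
Why: Ring-closing metathesis, in which the ruthenium carbene should load on the unhindered allyl terminus and close onto the acrylate to give the six-membered enoate lactone (loading on the vinyl group, which would lead to the butenolide, is slower), with Ti(OiPr)4 preventing chelation of the ester carbonyl to ruthenium.

Step 12
Reactants: 14 (2S)-1-[(2R,4R,6R)-2-phenyl-6-[(E)-2-phenylethenyl]-1,3-dioxan-4-yl]pent-4-en-2-ol; 19 (6R)-6-ethenyl-5,6-dihydro-2H-pyran-2-one
Product: 20 (6R)-6-{(1E,4S)-4-hydroxy-5-[(2R,4R,6R)-2-phenyl-6-[(E)-2-phenylethenyl]-1,3-dioxan-4-yl]pent-1-en-1-yl}-5,6-dihydro-2H-pyran-2-one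
Conditions: second-generation Hoveyda–Grubbs catalyst RuCl2(SIMes)(=CH-C6H4-2-OiPr) (10 mol%), 19 (3 equiv), CH2Cl2, 40 °C
Reagents that add atoms: none
Why: Olefin cross-metathesis of the terminal alkene of 14 with the allylically oxygenated vinyl group of 19 should give the E C1'=C2' alkene without a protecting group on the C4' hydroxyl; the electron-poor ring enoate and the internal styryl alkene, which is branched at the dioxane carbon and kept as an acetal and not a free allylic alcohol, should stay out, and C6 and C4' are not touched.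

Step 13
Reactants: 20 (6R)-6-{(1E,4S)-4-hydroxy-5-[(2R,4R,6R)-2-phenyl-6-[(E)-2-phenylethenyl]-1,3-dioxan-4-yl]pent-1-en-1-yl}-5,6-dihydro-2H-pyran-2-one
Product: 21 (6R)-6-[(1E,4S,6R,8R,9E)-4,6,8-trihydroxy-10-phenyldeca-1,9-dien-1-yl]-5,6-dihydro-2H-pyran-2-one
Conditions: AcOH/H2O (4:1), THF, 40 °C
Reagents that add atoms: none
Why: Acid-catalysed acetal hydrolysis cleaves only the two benzylidene C–O bonds, so C6' and C8' keep their configuration, and dilute acetic acid is chosen because it should be too weak to ionise the cinnamyl C8'–O bond or the allylic C6–O bond of the lactone.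

**Compound list**

1 | propane-1,3-diol | OCCCO | starting material
2 | 3-[(tert-butyldiphenylsilyl)oxy]propan-1-ol | CC(C)(C)[Si](c1ccccc1)(c1ccccc1)OCCCO | intermediate
3 | 3-[(tert-butyldiphenylsilyl)oxy]propanal | CC(C)(C)[Si](c1ccccc1)(c1ccccc1)OCCC=O | intermediate
4 | (3S)-1-[(tert-butyldiphenylsilyl)oxy]hex-5-en-3-yl diisopinocampheylborinate (not isolated) | CC(C)(C)[Si](c1ccccc1)(c1ccccc1)OCC[C@@H](OB([C@@H]1C[C@@H]2C[C@H]([C@H]1C)C2(C)C)[C@@H]1C[C@@H]2C[C@H]([C@H]1C)C2(C)C)CC=C | intermediate
5 | (3S)-1-[(tert-butyldiphenylsilyl)oxy]hex-5-en-3-ol | CC(C)(C)[Si](c1ccccc1)(c1ccccc1)OCC[C@@H](O)CC=C | intermediate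
6 | 1-phenylprop-2-en-1-ol (racemic) | C=CC(O)c1ccccc1 | starting material
7 | (2E,5S)-7-[(tert-butyldiphenylsilyl)oxy]-1-phenylhept-2-ene-1,5-diol (both C1 epimers) | CC(C)(C)[Si](c1ccccc1)(c1ccccc1)OCC[C@@H](O)C/C=C/C(O)c1ccccc1 | intermediate
8 | benzaldehyde dimethyl acetal, (dimethoxymethyl)benzene | COC(OC)c1ccccc1 | starting material
9 | (1E,5R)-7-[(tert-butyldiphenylsilyl)oxy]-1-phenylhept-1-ene-3,5-diol (C3 epimers, not isolated) | CC(C)(C)[Si](c1ccccc1)(c1ccccc1)OCC[C@@H](O)CC(O)/C=C/c1ccccc1 | intermediate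
10 | tert-butyl{2-[(2R,4R,6R)-2-phenyl-6-[(E)-2-phenylethenyl]-1,3-dioxan-4-yl]ethoxy}diphenylsilane (all-cis) | CC(C)(C)[Si](c1ccccc1)(c1ccccc1)OCC[C@@H]1C[C@H](/C=C/c2ccccc2)O[C@H](c2ccccc2)O1 | intermediate
11 | 2-[(2R,4R,6R)-2-phenyl-6-[(E)-2-phenylethenyl]-1,3-dioxan-4-yl]ethan-1-ol | OCC[C@@H]1C[C@H](/C=C/c2ccccc2)O[C@H](c2ccccc2)O1 | intermediate
12 | 2-[(2R,4S,6R)-2-phenyl-6-[(E)-2-phenylethenyl]-1,3-dioxan-4-yl]acetaldehyde | O=CC[C@@H]1C[C@H](/C=C/c2ccccc2)O[C@H](c2ccccc2)O1 | intermediate
13 | (2S)-1-[(2R,4R,6R)-2-phenyl-6-[(E)-2-phenylethenyl]-1,3-dioxan-4-yl]pent-4-en-2-yl diisopinocampheylborinate (not isolated) | C=CC[C@H](OB([C@@H]1C[C@@H]2C[C@H]([C@H]1C)C2(C)C)[C@@H]1C[C@@H]2C[C@H]([C@H]1C)C2(C)C)C[C@@H]1C[C@H](/C=C/c2ccccc2)O[C@H](c2ccccc2)O1 | intermediate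
14 | (2S)-1-[(2R,4R,6R)-2-phenyl-6-[(E)-2-phenylethenyl]-1,3-dioxan-4-yl]pent-4-en-2-ol | C=CC[C@H](O)C[C@@H]1C[C@H](/C=C/c2ccccc2)O[C@H](c2ccccc2)O1 | intermediate
15 | acrolein (prop-2-enal) | C=CC=O | starting material
16 | (3R)-hexa-1,5-dien-3-yl diisopinocampheylborinate (not isolated) | C=CC[C@H](C=C)OB([C@H]1C[C@H]2C[C@@H]([C@@H]1C)C2(C)C)[C@H]1C[C@H]2C[C@@H]([C@@H]1C)C2(C)C | intermediate
17 | (3R)-hexa-1,5-dien-3-ol | C=CC[C@H](C=C)O | intermediate
18 | (3R)-hexa-1,5-dien-3-yl prop-2-enoate | C=CC[C@H](C=C)OC(=O)C=C | intermediate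
19 | (6R)-6-ethenyl-5,6-dihydro-2H-pyran-2-one | O=C1C=CC[C@H](C=C)O1 | intermediate
20 | (6R)-6-{(1E,4S)-4-hydroxy-5-[(2R,4R,6R)-2-phenyl-6-[(E)-2-phenylethenyl]-1,3-dioxan-4-yl]pent-1-en-1-yl}-5,6-dihydro-2H-pyran-2-one | O=C1C=CC[C@H](/C=C/C[C@H](O)C[C@@H]2C[C@H](/C=C/c3ccccc3)O[C@H](c3ccccc3)O2)O1 | intermediate
21 | (6R)-6-[(1E,4S,6R,8R,9E)-4,6,8-trihydroxy-10-phenyldeca-1,9-dien-1-yl]-5,6-dihydro-2H-pyran-2-one | O=C1C=CC[C@H](/C=C/C[C@H](O)C[C@@H](O)C[C@@H](O)/C=C/c2ccccc2)O1 | target

**Step count and risks**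

Total step count: 13. Longest linear sequence: 10 steps (steps 1 to 8, 12 and 13); steps 9 to 11 build the lactone fragment.

Steps most likely to fail:

Step 5. Equilibration may stall before both C10' epimers have converged, leaving C8' epimers or the anti acetal. Ionisation of the 1-phenylallyl system may also divert material into cyclodehydration (dihydropyran) or elimination to a phenyldiene. The fallback sets out from 7 and comes back at 10, using stepwise known chemistry.
- Selective oxidation of the benzylic allylic alcohol with MnO2 (CH2Cl2, rt) should give (2E,5S)-7-[(tert-butyldiphenylsilyl)oxy]-5-hydroxy-1-phenylhept-2-en-1-one F1.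
- Base-catalysed hemiacetal oxa-Michael addition (PhCHO, KOtBu cat., THF, 0 °C) should then close the thermodynamic syn acetal, all-cis 2-[6-{2-[(tert-butyldiphenylsilyl)oxy]ethyl}-2-phenyl-1,3-dioxan-4-yl]-1-phenylethan-1-one F2.
- NaBH4 (MeOH, 0 °C) should give all-cis 2-[6-{2-[(tert-butyldiphenylsilyl)oxy]ethyl}-2-phenyl-1,3-dioxan-4-yl]-1-phenylethan-1-ol F3 as carbinol epimers.
- Dehydration with the Burgess reagent (toluene, 60 °C) toward the only available β-hydrogens should give the E styrene 10.

Step 12. The ruthenium carbene may engage the styryl alkene (chain truncation with loss of styrene), 14 may homodimerise, or the allylically oxygenated vinyl group of 19 may turn over too slowly. The fallback sets out from 14 and comes back at 21, building the lactone on the chain.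
- TESOTf and 2,6-lutidine (CH2Cl2, −78 °C) should give the C4' triethylsilyl ether of 14 F4.
- Cross-metathesis with excess acrolein (second-generation Hoveyda–Grubbs catalyst, CH2Cl2, 40 °C) should give the (E)-enal, (2E,5S)-6-[all-cis-2-phenyl-6-styryl-1,3-dioxan-4-yl]-5-(triethylsilyloxy)hex-2-enal F5.
- Brown allylation with (+)-Ipc2B(allyl) (Et2O, −78 °C) should form the diisopinocampheylborinate of the C6 carbinol F6, which NaOH/H2O2 cleaves to the (6R)-allylic alcohol, the C6 hydroxy triene F7.
- Acryloyl chloride and Et3N (CH2Cl2, 0 °C) should give the C6 acrylate F8.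
- Ring-closing metathesis (first-generation Grubbs catalyst, Ti(OiPr)4, CH2Cl2, reflux) should give the C4' triethylsilyl ether of 20 F9.
- AcOH/H2O/THF at 40 °C should remove the silyl ether and the acetal together to give 21.

Step 13. Hydrolysis of the benzylidene acetal may be too slow under acid mild enough to spare the lactone; forcing it invites ionisation at the cinnamyl C8'–O bond (epimerisation or allylic transposition) and at the allylic C6–O bond. The fallback sets out from 14 and comes back at 21 by removing the acetal before the lactone is present.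
- Methanolysis of 14 (camphorsulfonic acid cat., MeOH, rt), where methanol can serve as acetal acceptor and any C8' epimer can be separated, should give (1E,3R,5R,7S)-1-phenyldeca-1,9-diene-3,5,7-triol F10.
- Cross-metathesis of the unprotected triol with 19 (second-generation Hoveyda–Grubbs catalyst, CH2Cl2/EtOAc, 40 °C) should give 21 directly, so the last step is neutral.

**Further compounds**

F1 | step 5 | (2E,5S)-7-[(tert-butyldiphenylsilyl)oxy]-5-hydroxy-1-phenylhept-2-en-1-one | CC(C)(C)[Si](c1ccccc1)(c1ccccc1)OCC[C@@H](O)C/C=C/C(=O)c1ccccc1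
F2 | step 5 | all-cis 2-[6-{2-[(tert-butyldiphenylsilyl)oxy]ethyl}-2-phenyl-1,3-dioxan-4-yl]-1-phenylethan-1-one | CC(C)(C)[Si](c1ccccc1)(c1ccccc1)OCC[C@@H]1C[C@H](CC(=O)c2ccccc2)O[C@H](c2ccccc2)O1
F3 | step 5 | all-cis 2-[6-{2-[(tert-butyldiphenylsilyl)oxy]ethyl}-2-phenyl-1,3-dioxan-4-yl]-1-phenylethan-1-ol (carbinol epimers) | CC(C)(C)[Si](c1ccccc1)(c1ccccc1)OCC[C@@H]1C[C@H](CC(O)c2ccccc2)O[C@H](c2ccccc2)O1
F4 | step 12 | C4' triethylsilyl ether of 14 | C=CC[C@H](O[Si](CC)(CC)CC)C[C@@H]1C[C@H](/C=C/c2ccccc2)O[C@H](c2ccccc2)O1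
F5 | step 12 | (2E,5S)-6-[all-cis-2-phenyl-6-styryl-1,3-dioxan-4-yl]-5-(triethylsilyloxy)hex-2-enal | O=C/C=C/C[C@H](O[Si](CC)(CC)CC)C[C@@H]1C[C@H](/C=C/c2ccccc2)O[C@H](c2ccccc2)O1
F6 | step 12 | diisopinocampheylborinate of the C6 carbinol (not isolated) | C=CC[C@H](/C=C/C[C@H](O[Si](CC)(CC)CC)C[C@@H]1C[C@H](/C=C/c2ccccc2)O[C@H](c2ccccc2)O1)OB([C@H]1C[C@H]2C[C@@H]([C@@H]1C)C2(C)C)[C@H]1C[C@H]2C[C@@H]([C@@H]1C)C2(C)C
F7 | step 12 | C6 hydroxy triene, (6R) allylic alcohol | C=CC[C@H](/C=C/C[C@H](O[Si](CC)(CC)CC)C[C@@H]1C[C@H](/C=C/c2ccccc2)O[C@H](c2ccccc2)O1)O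
F8 | step 12 | C6 acrylate | C=CC[C@H](/C=C/C[C@H](O[Si](CC)(CC)CC)C[C@@H]1C[C@H](/C=C/c2ccccc2)O[C@H](c2ccccc2)O1)OC(=O)C=C
F9 | step 12 | C4' triethylsilyl ether of 20 | O=C1C=CC[C@H](/C=C/C[C@H](O[Si](CC)(CC)CC)C[C@@H]2C[C@H](/C=C/c3ccccc3)O[C@H](c3ccccc3)O2)O1
F10 | step 13 | (1E,3R,5R,7S)-1-phenyldeca-1,9-diene-3,5,7-triol | C=CC[C@H](O)C[C@@H](O)C[C@@H](O)/C=C/c1ccccc1
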